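**Plan**
- Cuts: the C11=C12 and C11'=C12' double bonds (two Horner–Wadsworth–Emmons reactions on trienedial 30), then C6–C7 and C8'–C9' (Sonogashira couplings), then C5'–CH3 (Negishi), and last C4'–C5', C5'–C6' and C4'–O of the diol ring together.
- Enabling feature: in ring C1'–C6' the oxygen-bearing C4', the substituted vinylic C5' and the alkyne-bearing C6' lie in a row. This is the imprint of one halocarbene carbon (C5') pushed into the C4'=C6' bond of a cyclopentene, and the neighbouring C3'–O can pass an oxygen to C4' on its own face.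
- Forward: cyclopentenone 5 → carbinol 6 → carbonate 7 → ring enlargement to the cyclohexene with fused dioxolanone (10) → methyl, free alkyne, C15 phosphonate 20. The left ring comes ready-made from ketoisophorone (21 → triflate 25 → phosphonate 29). Chain: 29 + 30 → C25 aldehyde 31, then 31 + 20 → C40, then desilylation.
- Stereochemistry: C3' by CBS reduction; C4' relayed from C3' through the tethered carbonate (cis); C3 by ene-reductase reduction of 21, relayed to the carbinol by hydride approach. The E double bonds come from 16, 26 and 30 (retention in the couplings) and from E-selective olefinations.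
- Remark: primed locants (carotenoid numbering) belong to the ring with the cis-3',4'-diol; 1, 3, 8, 15, 21, 26 and 30 are taken as purchasable.

Key step: step 5

**Route**

Step 1
Reactants: 1 4,4-dimethylcyclopentane-1,3-dione
Product: 2 5,5-dimethyl-3-(2-methylpropoxy)cyclopent-2-en-1-one
Conditions: i-BuOH, TsOH·H2O (cat.), toluene, reflux, Dean–Stark
Reagents that add atoms: 2-methylpropan-1-ol, CC(C)CO
Why: Acid-catalysed enol etherification of a cyclic 1,3-dione (vinylogous ester formation), in which the alcohol should attack the carbonyl remote from the quaternary carbon, as in the six-ring analogue, so that the ketone next to CMe2 remains.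

Step 2
Reactants: 2 5,5-dimethyl-3-(2-methylpropoxy)cyclopent-2-en-1-one; 3 ethynyltri(propan-2-yl)silane
Product: 5 4,4-dimethyl-3-[(triisopropylsilyl)ethynyl]cyclopent-2-en-1-one, via tertiary propargylic alcohol 4 (not isolated)
Conditions: 3, n-BuLi, THF, −78 °C; then 2, −78 → 0 °C; then 1 M HCl, rt
Reagents that add atoms: none
Why: Stork–Danheiser carbonyl transposition, in which the slim lithium acetylide adds to the neopentyl ketone of the vinylogous ester and acid hydrolysis of the enol ether with loss of water moves the carbonyl to the former enol ether carbon.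

Step 3
Reactants: 5 4,4-dimethyl-3-[(triisopropylsilyl)ethynyl]cyclopent-2-en-1-one
Product: 6 (1S)-4,4-dimethyl-3-[(triisopropylsilyl)ethynyl]cyclopent-2-en-1-ol
Conditions: (R)-Me-CBS oxazaborolidine (0.2 equiv), catecholborane, toluene, −78 °C
Reagents that add atoms: none
Why: Corey–Bakshi–Shibata reduction, in which the (R)-oxazaborolidine binds the ketone with the alkenyl arm as the large group and delivers hydride to the face that gives the (S)-carbinol (C3'), while catecholborane at −78 °C should leave the C=C bond and the alkyne alone.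

Step 4
Reactants: 6 (1S)-4,4-dimethyl-3-[(triisopropylsilyl)ethynyl]cyclopent-2-en-1-ol
Product: 7 tert-butyl (1S)-4,4-dimethyl-3-[(triisopropylsilyl)ethynyl]cyclopent-2-en-1-yl carbonate
Conditions: Boc2O, DMAP (cat.), MeCN, rt
Reagents that add atoms: di-tert-butyl dicarbonate, CC(C)(C)OC(=O)OC(=O)OC(C)(C)C
Why: DMAP-catalysed O-acylation of the secondary allylic alcohol (carbonate formation), which does not touch the stereocentre.

Step 5
Reactants: 7 tert-butyl (1S)-4,4-dimethyl-3-[(triisopropylsilyl)ethynyl]cyclopent-2-en-1-yl carbonate; 8 bromoform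
Product: 10 (3aS,7aS)-4-bromo-6,6-dimethyl-5-[(triisopropylsilyl)ethynyl]-3a,6,7,7a-tetrahydro-1,3-benzodioxol-2-one, via dibromocyclopropane 9 (not isolated)
Conditions: CHBr3 (8), 50% aq NaOH, BnEt3NCl (cat.), CH2Cl2, 0 °C → rt; crude 9, then AgOSO2CF3, NaHCO3, CH2Cl2, 0 °C → rt, dark
Reagents that add atoms: none
Why: Singlet CBr2 made at the phase boundary should add in one cheletropic step to the only alkene of 7 (the silyl-capped alkyne is shielded and less nucleophilic), forming C4'–C5' and C5'–C6' as the fused cyclopropane 9. Silver ion then removes the bromide lying over the five-membered ring while the C4'–C6' bond opens in the disrotatory sense, so the six-membered ring arises by strain-driven one-carbon enlargement (not by an end-to-end closure) as a 2-bromoallyl cation over C4'–C5'–C6'. The carbonyl oxygen of the carbonate on C3' closes the dioxolanone by 5-exo attack on the C4' terminus and the tert-butyl cation leaves as 2-methylpropene, the acid being taken up by NaHCO3. The closest known reaction type is the silver-promoted ring expansion of 6,6-dibromobicyclo[3.1.0]hexanes to 2-bromocyclohex-2-enyl esters with capture by a neighbouring acyl oxygen, joined to the familiar cyclisation of tert-butyl carbonates onto cations. The new C4' stereocentre is set by C3', because the tether reaches C4' only from the face carrying the C3'–O bond; the fusion is therefore cis whichever face the carbene took, both cyclopropane isomers giving the same planar cation. The regioselectivity needed (C4', not the propargylic C6') rests on the same tether, since attack at the neopentyl C6' would require a bridged seven-membered ring, and capture at C4' keeps C5'=C6' conjugated to the alkyne with bromine marking C5'.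

Step 6
Reactants: 10 (3aS,7aS)-4-bromo-6,6-dimethyl-5-[(triisopropylsilyl)ethynyl]-3a,6,7,7a-tetrahydro-1,3-benzodioxol-2-one
Product: 11 (1S,2S)-3-bromo-5,5-dimethyl-4-[(triisopropylsilyl)ethynyl]cyclohex-3-ene-1,2-diol
Conditions: K2CO3, MeOH, rt
Reagents that add atoms: none
Why: Base-catalysed methanolysis (transesterification) of the five-membered cyclic carbonate frees the cis-diol without change at C3' or C4', the hindered C-silyl group and the vinyl bromide being inert to K2CO3 in MeOH.

Step 7
Reactants: 11 (1S,2S)-3-bromo-5,5-dimethyl-4-[(triisopropylsilyl)ethynyl]cyclohex-3-ene-1,2-diol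
Product: 12 bis(tert-butyldimethylsilyl) ether of 11
Conditions: TBSOTf, 2,6-lutidine, CH2Cl2, 0 °C → rt
Reagents that add atoms: tert-butyldimethylsilyl trifluoromethanesulfonate, CC(C)(C)[Si](C)(C)OS(=O)(=O)C(F)(F)F
Why: Silylation with the silyl triflate caps both hindered secondary hydroxyls, so that no allylic leaving group remains when palladium chemistry begins.

Step 8
Reactants: 12 bis(tert-butyldimethylsilyl) ether of 11
Product: 13 (1S,2R)-3,5,5-trimethyl-4-[(triisopropylsilyl)ethynyl]cyclohex-3-ene-1,2-diyl bis(tert-butyldimethylsilyl) ether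
Conditions: MeZnCl, Pd(P(t-Bu)3)2 (5 mol %), THF/NMP, 60 °C
Reagents that add atoms: methylzinc chloride, C[Zn]Cl
Why: Negishi cross-coupling, in which the electron-rich zerovalent palladium catalyst inserts into the alkenyl C5'–Br bond, methyl is transferred from zinc and reductive elimination installs the C5' methyl group on the ring-locked double bond.

Step 9
Reactants: 13 (1S,2R)-3,5,5-trimethyl-4-[(triisopropylsilyl)ethynyl]cyclohex-3-ene-1,2-diyl bis(tert-butyldimethylsilyl) ether
Product: 14 (1S,2R)-4-ethynyl-3,5,5-trimethylcyclohex-3-ene-1,2-diyl bis(tert-butyldimethylsilyl) ether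
Conditions: Bu4NF (1.05 equiv), THF, −20 °C
Reagents that add atoms: none
Why: Fluoride-induced protodesilylation of the alkynylsilane, whose C(sp)–Si bond should be cleaved much faster than the two hindered secondary O–Si bonds at low temperature with one equivalent of fluoride.

Step 10
Reactants: 15 ethyl 3-oxobutanoate
Product: 16 ethyl (2E)-3-{[(trifluoromethyl)sulfonyl]oxy}but-2-enoate
Conditions: Tf2O, aq Me4NOH, hexane, 5 °C
Reagents that add atoms: trifluoromethanesulfonic anhydride, O=S(=O)(OS(=O)(=O)C(F)(F)F)C(F)(F)F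
Why: Stereoselective enol triflation of a β-keto ester, in which the non-chelating tetramethylammonium enolate should give the (E)-enol triflate that carries the future C9'=C10' geometry.

Step 11
Reactants: 14 (1S,2R)-4-ethynyl-3,5,5-trimethylcyclohex-3-ene-1,2-diyl bis(tert-butyldimethylsilyl) ether; 16 ethyl (2E)-3-{[(trifluoromethyl)sulfonyl]oxy}but-2-enoate
Product: 17 ethyl (2E)-5-[(3R,4S)-3,4-bis(tert-butyldimethylsilyloxy)-2,6,6-trimethylcyclohex-1-en-1-yl]-3-methylpent-2-en-4-ynoate
Conditions: PdCl2(PPh3)2 (5 mol %), CuI (10 mol %), Et3N, THF, rt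
Reagents that add atoms: none
Why: Sonogashira coupling of the terminal alkyne with the alkenyl triflate forms C8'–C9' with retention of the (E) geometry of the triflate.

Step 12
Reactants: 17 ethyl (2E)-5-[(3R,4S)-3,4-bis(tert-butyldimethylsilyloxy)-2,6,6-trimethylcyclohex-1-en-1-yl]-3-methylpent-2-en-4-ynoate
Product: 18 (2E)-5-[(3R,4S)-3,4-bis(tert-butyldimethylsilyloxy)-2,6,6-trimethylcyclohex-1-en-1-yl]-3-methylpent-2-en-4-yn-1-ol
Conditions: i-Bu2AlH, CH2Cl2, −78 °C; Rochelle salt work-up
Reagents that add atoms: none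
Why: Hydride (DIBAL) reduction of the conjugated ester in 1,2-fashion gives the allylic alcohol, silyl ethers and enyne being unaffected at −78 °C.

Step 13
Reactants: 18 (2E)-5-[(3R,4S)-3,4-bis(tert-butyldimethylsilyloxy)-2,6,6-trimethylcyclohex-1-en-1-yl]-3-methylpent-2-en-4-yn-1-ol
Product: 20 diethyl {(2E)-5-[(3R,4S)-3,4-bis(tert-butyldimethylsilyloxy)-2,6,6-trimethylcyclohex-1-en-1-yl]-3-methylpent-2-en-4-yn-1-yl}phosphonate, via allylic bromide 19 (not isolated)
Conditions: CBr4, PPh3, CH2Cl2, −20 → 0 °C; silica plug; then P(OEt)3, 80 °C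
Reagents that add atoms: tetrabromomethane, BrC(Br)(Br)Br (bromine of 19 only); triethyl phosphite, CCOP(OCC)OCC
Why: Appel bromination of the primary allylic alcohol under neutral conditions followed by Michaelis–Arbuzov reaction of the labile bromide with triethyl phosphite gives the allylic phosphonate.

Step 14
Reactants: 21 2,6,6-trimethylcyclohex-2-ene-1,4-dione (ketoisophorone)
Product: 22 (6R)-2,2,6-trimethylcyclohexane-1,4-dione
Conditions: ene reductase OYE2 (old yellow enzyme), NADP+ (cat.), glucose dehydrogenase, D-glucose, phosphate buffer pH 7, 30 °C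
Reagents that add atoms: none
Why: Enzymatic (old yellow enzyme) reduction of the activated C=C bond with cofactor recycling, a benchmark transformation of this very substrate, should set the methyl-bearing centre as (6R).

Step 15
Reactants: 22 (6R)-2,2,6-trimethylcyclohexane-1,4-dione
Product: 23 (4R,6R)-4-hydroxy-2,2,6-trimethylcyclohexan-1-one
Conditions: LiBH(s-Bu)3, THF, −78 °C
Reagents that add atoms: none
Why: Chemo- and diastereoselective hydride reduction, in which the bulky borohydride reaches only the unhindered C4 carbonyl and from the equatorial side (the axial 2-methyl group blocks axial approach), giving the axial (4R) alcohol trans to the 6-methyl group.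

Step 16
Reactants: 23 (4R,6R)-4-hydroxy-2,2,6-trimethylcyclohexan-1-one
Product: 24 (4R,6R)-4-(tert-butyldimethylsilyloxy)-2,2,6-trimethylcyclohexan-1-one
Conditions: TBSCl, imidazole, DMF, rt
Reagents that add atoms: tert-butyldimethylsilyl chloride, CC(C)(C)[Si](C)(C)Cl
Why: Standard imidazole-mediated silylation of the secondary alcohol.

Step 17
Reactants: 24 (4R,6R)-4-(tert-butyldimethylsilyloxy)-2,2,6-trimethylcyclohexan-1-one
Product: 25 (4R)-4-(tert-butyldimethylsilyloxy)-2,6,6-trimethylcyclohex-1-en-1-yl trifluoromethanesulfonate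
Conditions: LiN(i-Pr)2, THF, −78 → 0 °C; then PhNTf2, −78 °C → rt
Reagents that add atoms: N-phenylbis(trifluoromethanesulfonimide), O=S(=O)(N(c1ccccc1)S(=O)(=O)C(F)(F)F)C(F)(F)F
Why: Deprotonation at the only enolisable position gives the tetrasubstituted lithium enolate, which is O-sulfonylated to the enol triflate; the C6 centre is erased on purpose and C4 is untouched.

Step 18
Reactants: 25 (4R)-4-(tert-butyldimethylsilyloxy)-2,6,6-trimethylcyclohex-1-en-1-yl trifluoromethanesulfonate; 26 (2E)-3-methylpent-2-en-4-yn-1-ol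
Product: 27 (2E)-5-[(4R)-4-(tert-butyldimethylsilyloxy)-2,6,6-trimethylcyclohex-1-en-1-yl]-3-methylpent-2-en-4-yn-1-ol
Conditions: Pd(PPh3)4 (5 mol %), CuI (10 mol %), Et3N, DMF, 50 °C
Reagents that add atoms: none
Why: Sonogashira coupling of the hindered cyclohexenyl triflate with the terminal enynol forms C6–C7, the (E) geometry of C9=C10 coming unchanged from 26.

Step 19
Reactants: 27 (2E)-5-[(4R)-4-(tert-butyldimethylsilyloxy)-2,6,6-trimethylcyclohex-1-en-1-yl]-3-methylpent-2-en-4-yn-1-ol
Product: 29 diethyl {(2E)-5-[(4R)-4-(tert-butyldimethylsilyloxy)-2,6,6-trimethylcyclohex-1-en-1-yl]-3-methylpent-2-en-4-yn-1-yl}phosphonate, via allylic bromide 28 (not isolated)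
Conditions: CBr4, PPh3, CH2Cl2, −20 → 0 °C; silica plug; then P(OEt)3, 80 °C
Reagents that add atoms: tetrabromomethane, BrC(Br)(Br)Br (bromine of 28 only); triethyl phosphite, CCOP(OCC)OCC
Why: Appel bromination followed by Michaelis–Arbuzov reaction, as in step 13.

Step 20
Reactants: 29 diethyl {(2E)-5-[(4R)-4-(tert-butyldimethylsilyloxy)-2,6,6-trimethylcyclohex-1-en-1-yl]-3-methylpent-2-en-4-yn-1-yl}phosphonate; 30 (2E,4E,6E)-2,7-dimethylocta-2,4,6-trienedial
Product: 31 (2E,4E,6E,8E,10E)-13-[(4R)-4-(tert-butyldimethylsilyloxy)-2,6,6-trimethylcyclohex-1-en-1-yl]-2,7,11-trimethyltrideca-2,4,6,8,10-pentaen-12-ynal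
Conditions: NaN(SiMe3)2, THF, −78 °C; then added to 30 (3 equiv), −78 → 0 °C
Reagents that add atoms: none
Why: Horner–Wadsworth–Emmons olefination, in which the allylic phosphonate carbanion (made and consumed at −78 °C so that C9=C10 should keep its geometry) adds to one formyl group of the excess dialdehyde and the reversible addition is expected to lead to the (E) C11=C12 bond.

Step 21
Reactants: 31 (2E,4E,6E,8E,10E)-13-[(4R)-4-(tert-butyldimethylsilyloxy)-2,6,6-trimethylcyclohex-1-en-1-yl]-2,7,11-trimethyltrideca-2,4,6,8,10-pentaen-12-ynal; 20 diethyl {(2E)-5-[(3R,4S)-3,4-bis(tert-butyldimethylsilyloxy)-2,6,6-trimethylcyclohex-1-en-1-yl]-3-methylpent-2-en-4-yn-1-yl}phosphonate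
Product: 32 (3R,3'S,4'R)-3,3',4'-tris(tert-butyldimethylsilyloxy)-7,8,7',8'-tetradehydro-β,β-carotene (all-E)
Conditions: 20, NaN(SiMe3)2, THF, −78 °C; then 31, −78 → 0 °C, dark
Reagents that add atoms: none
Why: A second Horner–Wadsworth–Emmons olefination joins C11' to C12' and should again favour the (E) alkene, with the carbanion of 20 formed and used cold to keep the C9'=C10' geometry.

Step 22
Reactants: 32 (3R,3'S,4'R)-3,3',4'-tris(tert-butyldimethylsilyloxy)-7,8,7',8'-tetradehydro-β,β-carotene (all-E)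
Product: 33 (3R,3'S,4'R)-7,8,7',8'-tetradehydro-β,β-carotene-3,3',4'-triol (all-E; CNP0323983.1)
Conditions: Bu4NF, THF, rt, dark
Reagents that add atoms: none
Why: Fluoride cleavage of the three silyl ethers under non-acidic conditions should spare the polyene and the allylic C4'–O bond.

**Compound list**

1 | 4,4-dimethylcyclopentane-1,3-dione | CC1(C)CC(=O)CC1=O | starting material
2 | 5,5-dimethyl-3-(2-methylpropoxy)cyclopent-2-en-1-one | CC(C)COC1=CC(=O)C(C)(C)C1 | intermediate
3 | ethynyltri(propan-2-yl)silane (triisopropylsilylacetylene) | C#C[Si](C(C)C)(C(C)C)C(C)C | starting material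
4 | 5,5-dimethyl-3-(2-methylpropoxy)-1-[(triisopropylsilyl)ethynyl]cyclopent-2-en-1-ol (racemic; lithium alkoxide before the acid quench) | CC(C)COC1=CC(O)(C#C[Si](C(C)C)(C(C)C)C(C)C)C(C)(C)C1 | intermediate (not isolated)
5 | 4,4-dimethyl-3-[(triisopropylsilyl)ethynyl]cyclopent-2-en-1-one | CC(C)[Si](C(C)C)(C(C)C)C#CC1=CC(=O)CC1(C)C | intermediate
6 | (1S)-4,4-dimethyl-3-[(triisopropylsilyl)ethynyl]cyclopent-2-en-1-ol | CC(C)[Si](C(C)C)(C(C)C)C#CC1=C[C@@H](O)CC1(C)C | intermediate
7 | tert-butyl (1S)-4,4-dimethyl-3-[(triisopropylsilyl)ethynyl]cyclopent-2-en-1-yl carbonate | CC(C)[Si](C(C)C)(C(C)C)C#CC1=C[C@@H](OC(=O)OC(C)(C)C)CC1(C)C | intermediate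
8 | bromoform | BrC(Br)Br | starting material
9 | tert-butyl (2S)-6,6-dibromo-4,4-dimethyl-5-[(triisopropylsilyl)ethynyl]bicyclo[3.1.0]hexan-2-yl carbonate (either face of the cyclopropane) | CC(C)[Si](C(C)C)(C(C)C)C#CC12C(Br)(Br)C1[C@@H](OC(=O)OC(C)(C)C)CC2(C)C | intermediate (not isolated)
10 | (3aS,7aS)-4-bromo-6,6-dimethyl-5-[(triisopropylsilyl)ethynyl]-3a,6,7,7a-tetrahydro-1,3-benzodioxol-2-one (cis-fused 3',4'-carbonate) | CC(C)[Si](C(C)C)(C(C)C)C#CC1=C(Br)[C@H]2OC(=O)O[C@H]2CC1(C)C | intermediate
11 | (1S,2S)-3-bromo-5,5-dimethyl-4-[(triisopropylsilyl)ethynyl]cyclohex-3-ene-1,2-diol | CC(C)[Si](C(C)C)(C(C)C)C#CC1=C(Br)[C@@H](O)[C@@H](O)CC1(C)C | intermediate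
12 | bis(tert-butyldimethylsilyl) ether of 11 | CC(C)[Si](C(C)C)(C(C)C)C#CC1=C(Br)[C@@H](O[Si](C)(C)C(C)(C)C)[C@@H](O[Si](C)(C)C(C)(C)C)CC1(C)C | intermediate
13 | (1S,2R)-3,5,5-trimethyl-4-[(triisopropylsilyl)ethynyl]cyclohex-3-ene-1,2-diyl bis(tert-butyldimethylsilyl) ether | CC(C)[Si](C(C)C)(C(C)C)C#CC1=C(C)[C@@H](O[Si](C)(C)C(C)(C)C)[C@@H](O[Si](C)(C)C(C)(C)C)CC1(C)C | intermediate
14 | (1S,2R)-4-ethynyl-3,5,5-trimethylcyclohex-3-ene-1,2-diyl bis(tert-butyldimethylsilyl) ether | C#CC1=C(C)[C@@H](O[Si](C)(C)C(C)(C)C)[C@@H](O[Si](C)(C)C(C)(C)C)CC1(C)C | intermediate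
15 | ethyl 3-oxobutanoate (ethyl acetoacetate) | CCOC(=O)CC(C)=O | starting material
16 | ethyl (2E)-3-{[(trifluoromethyl)sulfonyl]oxy}but-2-enoate | CCOC(=O)/C=C(\C)OS(=O)(=O)C(F)(F)F | intermediate
17 | ethyl (2E)-5-[(3R,4S)-3,4-bis(tert-butyldimethylsilyloxy)-2,6,6-trimethylcyclohex-1-en-1-yl]-3-methylpent-2-en-4-ynoate | CCOC(=O)/C=C(\C)C#CC1=C(C)[C@@H](O[Si](C)(C)C(C)(C)C)[C@@H](O[Si](C)(C)C(C)(C)C)CC1(C)C | intermediate
18 | (2E)-5-[(3R,4S)-3,4-bis(tert-butyldimethylsilyloxy)-2,6,6-trimethylcyclohex-1-en-1-yl]-3-methylpent-2-en-4-yn-1-ol | OC/C=C(\C)C#CC1=C(C)[C@@H](O[Si](C)(C)C(C)(C)C)[C@@H](O[Si](C)(C)C(C)(C)C)CC1(C)C | intermediate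
19 | allylic bromide of 18 (Br in place of the primary OH) | BrC/C=C(\C)C#CC1=C(C)[C@@H](O[Si](C)(C)C(C)(C)C)[C@@H](O[Si](C)(C)C(C)(C)C)CC1(C)C | intermediate (not isolated)
20 | diethyl {(2E)-5-[(3R,4S)-3,4-bis(tert-butyldimethylsilyloxy)-2,6,6-trimethylcyclohex-1-en-1-yl]-3-methylpent-2-en-4-yn-1-yl}phosphonate | CCOP(=O)(OCC)C/C=C(\C)C#CC1=C(C)[C@@H](O[Si](C)(C)C(C)(C)C)[C@@H](O[Si](C)(C)C(C)(C)C)CC1(C)C | intermediate
21 | 2,6,6-trimethylcyclohex-2-ene-1,4-dione (ketoisophorone) | CC1=CC(=O)CC(C)(C)C1=O | starting material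
22 | (6R)-2,2,6-trimethylcyclohexane-1,4-dione | O=C1C(C)(C)CC(=O)C[C@H]1C | intermediate
23 | (4R,6R)-4-hydroxy-2,2,6-trimethylcyclohexan-1-one | O=C1C(C)(C)C[C@H](O)C[C@H]1C | intermediate
24 | (4R,6R)-4-(tert-butyldimethylsilyloxy)-2,2,6-trimethylcyclohexan-1-one | O=C1C(C)(C)C[C@H](O[Si](C)(C)C(C)(C)C)C[C@H]1C | intermediate
25 | (4R)-4-(tert-butyldimethylsilyloxy)-2,6,6-trimethylcyclohex-1-en-1-yl trifluoromethanesulfonate | CC1=C(OS(=O)(=O)C(F)(F)F)C(C)(C)C[C@H](O[Si](C)(C)C(C)(C)C)C1 | intermediate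
26 | (2E)-3-methylpent-2-en-4-yn-1-ol | C#C/C(C)=C/CO | starting material
27 | (2E)-5-[(4R)-4-(tert-butyldimethylsilyloxy)-2,6,6-trimethylcyclohex-1-en-1-yl]-3-methylpent-2-en-4-yn-1-ol | CC1=C(C#C/C(C)=C/CO)C(C)(C)C[C@H](O[Si](C)(C)C(C)(C)C)C1 | intermediate
28 | allylic bromide of 27 (Br in place of the primary OH) | CC1=C(C#C/C(C)=C/CBr)C(C)(C)C[C@H](O[Si](C)(C)C(C)(C)C)C1 | intermediate (not isolated)
29 | diethyl {(2E)-5-[(4R)-4-(tert-butyldimethylsilyloxy)-2,6,6-trimethylcyclohex-1-en-1-yl]-3-methylpent-2-en-4-yn-1-yl}phosphonate | CC1=C(C#C/C(C)=C/CP(=O)(OCC)OCC)C(C)(C)C[C@H](O[Si](C)(C)C(C)(C)C)C1 | intermediate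
30 | (2E,4E,6E)-2,7-dimethylocta-2,4,6-trienedial | O=C/C(C)=C/C=C/C=C(\C)C=O | starting material
31 | (2E,4E,6E,8E,10E)-13-[(4R)-4-(tert-butyldimethylsilyloxy)-2,6,6-trimethylcyclohex-1-en-1-yl]-2,7,11-trimethyltrideca-2,4,6,8,10-pentaen-12-ynal | CC1=C(C#C/C(C)=C/C=C/C(C)=C/C=C/C=C(\C)C=O)C(C)(C)C[C@H](O[Si](C)(C)C(C)(C)C)C1 | intermediate
32 | (3R,3'S,4'R)-3,3',4'-tris(tert-butyldimethylsilyloxy)-7,8,7',8'-tetradehydro-β,β-carotene (all-E) | CC1=C(C#C/C(C)=C/C=C/C(C)=C/C=C/C=C(C)/C=C/C=C(\C)C#CC2=C(C)[C@@H](O[Si](C)(C)C(C)(C)C)[C@@H](O[Si](C)(C)C(C)(C)C)CC2(C)C)C(C)(C)C[C@H](O[Si](C)(C)C(C)(C)C)C1 | intermediate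
33 | (3R,3'S,4'R)-7,8,7',8'-tetradehydro-β,β-carotene-3,3',4'-triol (all-E; CNP0323983.1) | CC1=C(C#C/C(C)=C/C=C/C(C)=C/C=C/C=C(C)/C=C/C=C(\C)C#CC2=C(C)[C@@H](O)[C@@H](O)CC2(C)C)C(C)(C)C[C@H](O)C1 | target

**Count and risks**

Total step count: 22. Longest linear sequence: 14 steps (1 → 33 through steps 1–9, 11–13, 21 and 22).

Steps most likely to fail:

Step 5. After ionisation the hindered carbonyl oxygen may close too slowly, so that the allyl cation loses a proton or is captured by triflate, by water or at C6', and regio- and stereocontrol at C4' erode. The fallback sets out from 9 and returns at 11. The cation is trapped on purpose with water (AgNO3, CaCO3, aqueous acetone), which should give tert-butyl (1S)-3-bromo-2-hydroxy-5,5-dimethyl-4-[(triisopropylsilyl)ethynyl]cyclohex-3-en-1-yl carbonate F1 as a mixture of C4' epimers, any C6' adduct re-ionising to this conjugated isomer. Dess–Martin periodinane converges both epimers on tert-butyl (1S)-3-bromo-5,5-dimethyl-2-oxo-4-[(triisopropylsilyl)ethynyl]cyclohex-3-en-1-yl carbonate F2. CBS reduction of this α-bromoenone with (R)-Me-CBS and catecholborane then sets C4' under reagent control and should give tert-butyl (1S,2S)-3-bromo-2-hydroxy-5,5-dimethyl-4-[(triisopropylsilyl)ethynyl]cyclohex-3-en-1-yl carbonate F3. K2CO3 in MeOH removes the carbonate group and gives diol 11.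

Step 3. Facial discrimination by the oxazaborolidine may be poor, because the enone has no α-substituent and its saturated arm is a neopentyl-type CH2, which would lower the enantiomeric purity of the whole diol ring. The fallback sets out from 5 and returns at 6. Luche reduction (NaBH4, CeCl3, MeOH) gives racemic 4,4-dimethyl-3-[(triisopropylsilyl)ethynyl]cyclopent-2-en-1-ol F4. Kinetic resolution with Burkholderia cepacia lipase and vinyl acetate should, by the usual rule for secondary alcohols, acylate the (R)-enantiomer to (1R)-4,4-dimethyl-3-[(triisopropylsilyl)ethynyl]cyclopent-2-en-1-yl acetate F5 and leave the (S)-alcohol 6.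

Step 8. Oxidative addition at the tetrasubstituted C5'–Br bond, flanked by a silyloxy-bearing carbon, may be slow, so that reduction to the C5'–H compound or no conversion results. The fallback sets out from 12 and returns at 13 without palladium. Bromine–lithium exchange (t-BuLi, 2 equiv, THF, −78 °C) gives the vinyllithium derivative of 12 with lithium in place of bromine F6, which cannot eliminate the neighbouring silyloxy group because that would require a six-membered allene. Quenching with CH3I gives 13.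

**Further compounds**

F1 | step 5 | tert-butyl (1S)-3-bromo-2-hydroxy-5,5-dimethyl-4-[(triisopropylsilyl)ethynyl]cyclohex-3-en-1-yl carbonate (both C2 epimers) | CC(C)[Si](C(C)C)(C(C)C)C#CC1=C(Br)C(O)[C@@H](OC(=O)OC(C)(C)C)CC1(C)C
F2 | step 5 | tert-butyl (1S)-3-bromo-5,5-dimethyl-2-oxo-4-[(triisopropylsilyl)ethynyl]cyclohex-3-en-1-yl carbonate | CC(C)[Si](C(C)C)(C(C)C)C#CC1=C(Br)C(=O)[C@@H](OC(=O)OC(C)(C)C)CC1(C)C
F3 | step 5 | tert-butyl (1S,2S)-3-bromo-2-hydroxy-5,5-dimethyl-4-[(triisopropylsilyl)ethynyl]cyclohex-3-en-1-yl carbonate | CC(C)[Si](C(C)C)(C(C)C)C#CC1=C(Br)[C@@H](O)[C@@H](OC(=O)OC(C)(C)C)CC1(C)C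
F4 | step 3 | racemic 4,4-dimethyl-3-[(triisopropylsilyl)ethynyl]cyclopent-2-en-1-ol | CC(C)[Si](C(C)C)(C(C)C)C#CC1=CC(O)CC1(C)C
F5 | step 3 | (1R)-4,4-dimethyl-3-[(triisopropylsilyl)ethynyl]cyclopent-2-en-1-yl acetate | CC(C)[Si](C(C)C)(C(C)C)C#CC1=C[C@H](OC(C)=O)CC1(C)C
F6 | step 8 | vinyllithium derivative of 12 (lithium in place of bromine at C5') | CC(C)[Si](C(C)C)(C(C)C)C#CC1=C([Li])[C@@H](O[Si](C)(C)C(C)(C)C)[C@@H](O[Si](C)(C)C(C)(C)C)CC1(C)C
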